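**Retrosynthetic overview**
1. The strategy rests on the two ring-fusion carbons, C1 (quaternary, CH3) and C5 (CH): they are joined by the three-carbon bridge C2–C3–C4 of ring A (cyclopentane) and by the five-carbon bridge C6–C10 of ring B (cycloheptane).
2. Cutting C1–C5 and C8–C9 opens both rings to one chain: a C9=C10=C1 allene (methyl on C1) and a C5=C6(OSi)–C7=C8 siloxydiene hung on the C2–C3–C4 bridge, closed again by a platinum-triggered (4+3) cycloaddition.
3. The chain comes from two aldol bonds: C2–C3 (boron aldol of 3-methylbutan-2-one with 2-methylbuta-2,3-dienal, sets C2) and C4–C5 (chelation-controlled Mukaiyama aldol of a pent-3-en-2-one enol silane onto the C4 ketone, sets C4).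
4. After cyclisation the C9=C10 alkene is moved to C8=C9 by oxidation to the C6 dienone, hydroxyl-directed reduction at C6 and 1,4-hydrogenation of the ring diene; hydroxyl-directed epoxidation, vanilloylation and phenol release finish the target.
5. Ring order: ring A (C1–C5 bond) and ring B (C8–C9 bond) are formed in the same step, ring A leading.

Key step: step 9

Remark: the skeleton numbering above is used for all bicyclic compounds, α being the face of H5; the sense of induction in step 4 is assumed to be the usual one for methyl ketone enol diisopinocampheylborinates.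

**Step 1**
Reactants: 1 but-2-yne-1,4-diol
Product: 2 4-chlorobut-2-yn-1-ol
Conditions: SOCl2 (1 equiv), pyridine, benzene, 0 °C → rt; distillation
Reagents that add atoms: thionyl chloride, O=S(Cl)Cl
Why: Chlorodehydroxylation of one propargylic hydroxyl through its chlorosulfite; one equivalent of reagent limits the reaction to the monochloride, which should be separable from diol and dichloride.

**Step 2**
Reactants: 2 4-chlorobut-2-yn-1-ol
Product: 3 2-methylbuta-2,3-dien-1-ol
Conditions: MeMgBr (2.3 equiv), CuI (10 mol%), THF, −78 °C → rt; aq. NH4Cl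
Reagents that add atoms: methylmagnesium bromide, C[Mg]Br
Why: Copper-catalysed anti-SN2′ substitution of the propargylic chloride by the Grignard reagent gives the 1,1-disubstituted allene; the first equivalent only deprotonates the alcohol.

**Step 3**
Reactants: 3 2-methylbuta-2,3-dien-1-ol
Product: 4 2-methylbuta-2,3-dienal
Conditions: MnO2 (activated, excess), CH2Cl2, rt; filtered and used as a solution
Reagents that add atoms: none
Why: MnO2 oxidation of an allenylic (allylic-type) primary alcohol stops at the aldehyde; the volatile product is not concentrated to dryness.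

**Step 4**
Reactants: 5 3-methylbutan-2-one; 4 2-methylbuta-2,3-dienal
Product: 8 (5S)-5-hydroxy-2,6-dimethylocta-6,7-dien-3-one, via enol borinate 6 (not isolated), via boron aldolate 7 (not isolated)
Conditions: (+)-Ipc2BCl, Et3N, Et2O, 0 °C; then 4, −78 → −20 °C; H2O2, MeOH, pH 7 buffer, 0 °C
Reagents that add atoms: none
Why: Boron aldol of the methyl-side enol diisopinocampheylborinate through a cyclic transition state; the isopinocampheyl groups should direct the enolate to the Si face of the aldehyde, which gives the (S)-carbinol C2 (the antipodal reagent would be taken if the induction ran the other way).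

**Step 5**
Reactants: 8 (5S)-5-hydroxy-2,6-dimethylocta-6,7-dien-3-one
Product: 9 (5S)-5-[(tert-butyldimethylsilyl)oxy]-2,6-dimethylocta-6,7-dien-3-one
Conditions: TBSCl, imidazole, DMF, rt
Reagents that add atoms: tert-butyldimethylsilyl chloride, CC(C)(C)[Si](C)(C)Cl
Why: Standard imidazole-mediated silylation of a secondary alcohol; the bulky, weakly nucleophilic silyl ether oxygen is chosen so that it does not add to the platinum-activated allene in step 9.

**Step 6**
Reactants: 10 (E)-pent-3-en-2-one
Product: 11 trimethyl{[(3E)-penta-1,3-dien-2-yl]oxy}silane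
Conditions: TMSOTf, Et3N, Et2O, 0 °C
Reagents that add atoms: trimethylsilyl trifluoromethanesulfonate, C[Si](C)(C)OS(=O)(=O)C(F)(F)F
Why: Soft enolisation of the methyl ketone on its methyl side gives the cross-conjugated 2-siloxydiene, an established Mukaiyama donor that reacts at its terminal CH2.

**Step 7**
Reactants: 9 (5S)-5-[(tert-butyldimethylsilyl)oxy]-2,6-dimethylocta-6,7-dien-3-one; 11 trimethyl{[(3E)-penta-1,3-dien-2-yl]oxy}silane
Product: 12 (2E,6S,8S)-8-[(tert-butyldimethylsilyl)oxy]-6-hydroxy-9-methyl-6-(propan-2-yl)undeca-2,9,10-trien-4-one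
Conditions: MeAlCl2 (2.5 equiv), CH2Cl2, −78 °C (9 and Lewis acid first, then 11); aq. NaHCO3
Reagents that add atoms: none
Why: Mukaiyama aldol onto a ketone: the chelating aluminium Lewis acid ties the ketone and β-silyloxy oxygens into a six-membered chelate, and the enol silane attacks the face anti to the C2 substituent, which sets C4 with the 2,4-anti oxygen relationship; a silyl enol ether avoids the retro-aldol and proton-transfer problems of metal enolates with a hindered, enolisable ketone.

**Step 8**
Reactants: 12 (2E,6S,8S)-8-[(tert-butyldimethylsilyl)oxy]-6-hydroxy-9-methyl-6-(propan-2-yl)undeca-2,9,10-trien-4-one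
Product: 14 (2E,4Z,6R,8S)-4,8-bis[(tert-butyldimethylsilyl)oxy]-9-methyl-6-(propan-2-yl)-6-[(triethylsilyl)oxy]undeca-2,4,9,10-tetraene, via triethylsilyl ether 13 (not isolated)
Conditions: TESOTf, 2,6-lutidine, CH2Cl2, −78 °C; then TBSOTf, Et3N, −78 → 0 °C
Reagents that add atoms: triethylsilyl trifluoromethanesulfonate, CC[Si](CC)(CC)OS(=O)(=O)C(F)(F)F; tert-butyldimethylsilyl trifluoromethanesulfonate, CC(C)(C)[Si](C)(C)OS(=O)(=O)C(F)(F)F
Why: Silylation of the tertiary alcohol under a hindered pyridine base that does not enolise the ketone, then soft enolisation of the enone on its α′ side to the 2-siloxydiene; the Z enol ether, with the bulky C4 away from the propenyl group, is the thermodynamically preferred geometry.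

**Step 9**
Reactants: 14 (2E,4Z,6R,8S)-4,8-bis[(tert-butyldimethylsilyl)oxy]-9-methyl-6-(propan-2-yl)-6-[(triethylsilyl)oxy]undeca-2,4,9,10-tetraene
Product: 15 trans-fused cycloadduct: 2α-OTBS, 4β-OTES, 4α-isopropyl, 1β-methyl, 5α-H, 8β-methyl, C6=C7 TBS enol ether, C9=C10 alkene
Conditions: PtCl2 (10 mol%), 2,6-di-tert-butyl-4-methylpyridine (20 mol%), toluene, 80 °C
Reagents that add atoms: none
Why: Proposed new method: divalent platinum binds the allene and opens it to an allyl cation carrying platinum on C10; its tertiary end C1 is attacked by the nucleophilic C5 of the 2-siloxydiene, the C9 end then bonds to C8 of the siloxy-stabilised allyl cation so formed, and the resulting C10 platinum carbene can only take a hydride from C9 (C1 has none), which releases PtCl2 and leaves the C9=C10 alkene. The closest known reaction type is the PtCl2- or cationic-gold-catalysed intramolecular (4+3) cycloaddition of allene-dienes that carry substituents at the allene terminus and hydrogen at the tethered carbon and give trans-fused bicyclo[5.3.0]decadienes; an allene substituted only at its tethered carbon (so that a quaternary fusion carbon forms) and a 2-siloxydiene have not been put through it. Ring A closes first by 5-exo attack of C5 on C1 and ring B then by 7-endo bonding of C9 to C8, overall suprafacial on both partners. C5 is controlled by C4 (isopropyl pseudo-equatorial and the C6 branch trans to it in the forming cyclopentane, with the C2 silyl ether also pseudo-equatorial), C1 by the extended, exo-like approach that places its methyl group trans to H5, and C8 by the E-propenyl geometry (H8 cis to H5; this centre is removed in step 10). The step needs (4+3) closure in preference to monocyclisation or ring contraction, and it needs the trans fusion: the Z enol ether keeps the tether outside an accessible s-cis diene, the electron-rich diene is set up to capture the vinyl-platinum end, PtCl2 is the catalyst type under which the carbene ends by hydride shift, and the quaternary C1 cannot be lost by hydride shift.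

**Step 10**
Reactants: 15 trans-fused cycloadduct
Product: 16 2α-OTBS-4β-OTES-6-oxo-7,9-diene (ring-B dienone C6(=O)–C7=C8(CH3)–C9=C10)
Conditions: Pd(OAc)2 (1.1 equiv), MeCN, rt
Reagents that add atoms: none
Why: Saegusa–Ito oxidation: palladation of the enol silane at C7 and syn β-hydride elimination of the doubly allylic H8 give the C7=C8 enone in conjugation with C9=C10, removing the C8 stereocentre.

**Step 11**
Reactants: 16 2α-OTBS-4β-OTES-6-oxo-7,9-diene
Product: 17 2α,4β-dihydroxy-6-oxo-7,9-diene
Conditions: HF·pyridine, pyridine, THF, 0 → 40 °C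
Reagents that add atoms: none
Why: Fluoride cleavage of both silyl ethers under buffered, non-basic conditions, so that the β-hydroxy ketone should not undergo retro-aldol cleavage.

**Step 12**
Reactants: 17 2α,4β-dihydroxy-6-oxo-7,9-diene
Product: 18 2α-acetoxy-4β-hydroxy-6-oxo-7,9-diene
Conditions: Ac2O, pyridine, DMAP (cat.), CH2Cl2, 0 °C → rt
Reagents that add atoms: acetic anhydride, CC(=O)OC(C)=O
Why: Chemoselective acetylation: the secondary C2–OH is acylated while the tertiary C4–OH is inert under these conditions.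

**Step 13**
Reactants: 18 2α-acetoxy-4β-hydroxy-6-oxo-7,9-diene
Product: 19 2α-acetoxy-7,9-diene-4β,6α-diol
Conditions: Me4NBH(OAc)3, MeCN/AcOH, −20 °C → rt
Reagents that add atoms: none
Why: Evans–Saksena reduction: the 4β-oxygen binds boron and delivers hydride intramolecularly to the β face of the C6 ketone, which should give the 6α-alcohol (1,3-anti to the 4β-OH).

**Step 14**
Reactants: 19 2α-acetoxy-7,9-diene-4β,6α-diol
Product: 20 2α-acetoxy-8-ene-4β,6α-diol
Conditions: (η6-naphthalene)Cr(CO)3 (20 mol%), H2 (40 atm), THF, 45 °C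
Reagents that add atoms: none
Why: Chromium tricarbonyl-catalysed 1,4-hydrogenation, specific for 1,3-dienes held s-cis as in this ring: hydrogen adds to C7 and C10 and leaves the C8=C9 alkene, and esters, hydroxyl groups and the product alkene are not reduced.

**Step 15**
Reactants: 20 2α-acetoxy-8-ene-4β,6α-diol
Product: 21 2α-acetoxy-8α,9α-epoxy-4β,6α-diol
Conditions: VO(acac)2 (5 mol%), t-BuOOH, CH2Cl2, 0 °C → rt
Reagents that add atoms: tert-butyl hydroperoxide, CC(C)(C)OO
Why: Hydroxyl-directed epoxidation of a homoallylic alcohol: the vanadium alkoxide of the 6α-OH delivers oxygen to the α face of C8=C9 (the β face is also screened by the C1 methyl group), which sets C8 and C9.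

**Step 16**
Reactants: 22 vanillic acid
Product: 23 4-acetoxy-3-methoxybenzoic acid
Conditions: Ac2O, pyridine, rt; aq. HCl
Reagents that add atoms: acetic anhydride, CC(=O)OC(C)=O
Why: O-acetylation of the phenol; any mixed anhydride at the carboxyl group is hydrolysed on aqueous work-up.

**Step 17**
Reactants: 21 2α-acetoxy-8α,9α-epoxy-4β,6α-diol; 23 4-acetoxy-3-methoxybenzoic acid
Product: 25 6α-(4-acetoxy-3-methoxybenzoyl) ester of 21, via acid chloride 24 (not isolated)
Conditions: 23, (COCl)2, DMF (cat.), CH2Cl2, 0 °C → rt, concentrate; then 21, pyridine, DMAP (cat.), CH2Cl2, 0 °C → rt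
Reagents that add atoms: none
Why: Acylation with an acid chloride under nucleophilic catalysis; the secondary C6–OH reacts while the tertiary C4–OH and the epoxide do not.

**Step 18**
Reactants: 25 6α-(4-acetoxy-3-methoxybenzoyl) ester of 21
Product: 26 CNP0241679.3 (2α-acetoxy-8α,9α-epoxy-4β-hydroxy-6α-vanilloyloxy compound)
Conditions: pyrrolidine (3 equiv), CH2Cl2, 0 °C
Reagents that add atoms: none
Why: Aminolysis of the aryl acetate, an activated phenyl ester, is far faster than attack on the hindered secondary acetate at C2 or on the benzoate-type ester at C6, so only the phenol should be released.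

**Compound list**
1 | but-2-yne-1,4-diol | OCC#CCO | starting material
2 | 4-chlorobut-2-yn-1-ol | OCC#CCCl | intermediate
3 | 2-methylbuta-2,3-dien-1-ol | C=C=C(C)CO | intermediate
4 | 2-methylbuta-2,3-dienal | C=C=C(C)C=O | intermediate
5 | 3-methylbutan-2-one | CC(C)C(C)=O | starting material
6 | 3-methylbut-1-en-2-yl bis[(+)-isopinocampheyl]borinate (enol borinate) | C=C(OB([C@@H]1[C@@H](C)[C@@H]2C[C@H](C1)C2(C)C)[C@@H]1[C@@H](C)[C@@H]2C[C@H](C1)C2(C)C)C(C)C | intermediate
7 | bis[(+)-isopinocampheyl]borinate of 8 (boron aldolate) | C=C=C(C)[C@@H](OB([C@@H]1[C@@H](C)[C@@H]2C[C@H](C1)C2(C)C)[C@@H]1[C@@H](C)[C@@H]2C[C@H](C1)C2(C)C)CC(=O)C(C)C | intermediate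
8 | (5S)-5-hydroxy-2,6-dimethylocta-6,7-dien-3-one | C=C=C(C)[C@@H](O)CC(=O)C(C)C | intermediate
9 | (5S)-5-[(tert-butyldimethylsilyl)oxy]-2,6-dimethylocta-6,7-dien-3-one | C=C=C(C)[C@@H](O[Si](C)(C)C(C)(C)C)CC(=O)C(C)C | intermediate
10 | (E)-pent-3-en-2-one | C/C=C/C(C)=O | starting material
11 | trimethyl{[(3E)-penta-1,3-dien-2-yl]oxy}silane | C/C=C/C(=C)O[Si](C)(C)C | intermediate
12 | (2E,6S,8S)-8-[(tert-butyldimethylsilyl)oxy]-6-hydroxy-9-methyl-6-(propan-2-yl)undeca-2,9,10-trien-4-one | C=C=C(C)[C@@H](O[Si](C)(C)C(C)(C)C)C[C@@](O)(C(C)C)CC(=O)/C=C/C | intermediate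
13 | (2E,6S,8S)-8-[(tert-butyldimethylsilyl)oxy]-9-methyl-6-(propan-2-yl)-6-[(triethylsilyl)oxy]undeca-2,9,10-trien-4-one | C=C=C(C)[C@@H](O[Si](C)(C)C(C)(C)C)C[C@@](O[Si](CC)(CC)CC)(C(C)C)CC(=O)/C=C/C | intermediate
14 | (2E,4Z,6R,8S)-4,8-bis[(tert-butyldimethylsilyl)oxy]-9-methyl-6-(propan-2-yl)-6-[(triethylsilyl)oxy]undeca-2,4,9,10-tetraene (cyclisation precursor) | C=C=C(C)[C@@H](O[Si](C)(C)C(C)(C)C)C[C@@](O[Si](CC)(CC)CC)(C(C)C)/C=C(O[Si](C)(C)C(C)(C)C)/C=C/C | intermediate
15 | trans-fused cycloadduct: 1β-methyl, 2α-OTBS, 4β-OTES, 4α-isopropyl, 5α-H, 6-OTBS (C6=C7), 8β-methyl, C9=C10 | CC(C)(C)[Si](C)(C)OC2=C[C@H](C)C=C[C@@]3(C)[C@@H](O[Si](C)(C)C(C)(C)C)C[C@@](O[Si](CC)(CC)CC)(C(C)C)[C@H]23 | intermediate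
16 | 2α-OTBS-4β-OTES-6-oxo-7,9-diene | O=C2C=C(C)C=C[C@@]3(C)[C@@H](O[Si](C)(C)C(C)(C)C)C[C@@](O[Si](CC)(CC)CC)(C(C)C)[C@H]23 | intermediate
17 | 2α,4β-dihydroxy-6-oxo-7,9-diene | O=C2C=C(C)C=C[C@@]3(C)[C@@H](O)C[C@@](O)(C(C)C)[C@H]23 | intermediate
18 | 2α-acetoxy-4β-hydroxy-6-oxo-7,9-diene | O=C2C=C(C)C=C[C@@]3(C)[C@@H](OC(C)=O)C[C@@](O)(C(C)C)[C@H]23 | intermediate
19 | 2α-acetoxy-7,9-diene-4β,6α-diol | O[C@H]2C=C(C)C=C[C@@]3(C)[C@@H](OC(C)=O)C[C@@](O)(C(C)C)[C@H]23 | intermediate
20 | 2α-acetoxy-8-ene-4β,6α-diol | O[C@H]2CC(C)=CC[C@@]3(C)[C@@H](OC(C)=O)C[C@@](O)(C(C)C)[C@H]23 | intermediate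
21 | 2α-acetoxy-8α,9α-epoxy-4β,6α-diol | O[C@H]2C[C@@]3(C)O[C@H]3C[C@@]3(C)[C@@H](OC(C)=O)C[C@@](O)(C(C)C)[C@H]23 | intermediate
22 | vanillic acid (4-hydroxy-3-methoxybenzoic acid) | COc1cc(C(=O)O)ccc1O | starting material
23 | 4-acetoxy-3-methoxybenzoic acid | COc1cc(C(=O)O)ccc1OC(C)=O | intermediate
24 | 4-acetoxy-3-methoxybenzoyl chloride | COc1cc(C(Cl)=O)ccc1OC(C)=O | intermediate
25 | 6α-(4-acetoxy-3-methoxybenzoyl) ester of 21 | COc1cc(C(=O)O[C@H]2C[C@@]3(C)O[C@H]3C[C@@]3(C)[C@@H](OC(C)=O)C[C@@](O)(C(C)C)[C@H]23)ccc1OC(C)=O | intermediate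
26 | CNP0241679.3 | COc1cc(C(=O)O[C@H]2C[C@@]3(C)O[C@H]3C[C@@]3(C)[C@@H](OC(C)=O)C[C@@](O)(C(C)C)[C@H]23)ccc1O | target

**Step count**
Total: 18 steps. Longest linear sequence: 16 steps (steps 1–5, 7–15, 17 and 18).

**Steps most likely to fail**

1. Step 9. The platinum-bound allyl cation may be captured only once (the oxocarbenium ion loses its silyl group and the vinyl–platinum bond is protonated, giving a monocycle), the carbene may contract ring B by alkyl shift, or the enol ether may be cleaved by adventitious acid before cyclisation. Fallback by known oxyallyl-cation (4+3) chemistry, setting out from 12 and coming back at 15: step 8 is stopped after the first silylation and the triethylsilyl ether 13 is isolated. mCPBA (CH2Cl2, 0 °C) oxidises the more substituted allene double bond, and the allene oxide is opened by the liberated acid to the α-(3-chlorobenzoyloxy) methyl ketone F1 (C1 epimers, of no consequence). TBSOTf/Et3N turns both ketones into silyl enol ethers, giving the bis(enol ether) F2. TMSOTf (cat.) in CH2Cl2 at −78 °C ionises the tertiary allylic ester to a 2-siloxyallyl cation, which adds across the diene termini and makes the same C1–C5 and C8–C9 bonds, giving the ring-B C10 ketone F3; its fusion geometry would have to be confirmed at this stage. KHMDS/PhNTf2 gives the C9=C10 enol triflate F4, and Pd(OAc)2, PPh3, Bu3N, HCO2H (DMF, 60 °C) reduces it to 15.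

2. Step 7. The Lewis acid may fail to hold the silyl ether in a chelate (poor facial selectivity at C4), may engage the allene, or the hindered ketone may react too slowly so that the enone product consumes the enol silane. Fallback setting out from 9 and coming back at 12: the lithium enolate of N-methoxy-N-methylacetamide (LiHMDS, THF, −78 °C, with CeCl3 if enolisation of 9 competes) adds to the ketone to give the β-hydroxy Weinreb amide F5, whose C4 epimers can be separated if facial control is incomplete. (E)-Prop-1-enylmagnesium bromide (THF, 0 °C, in excess to allow for the free hydroxyl) then converts the amide into enone 12.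

3. Step 14. The chromium catalyst may fail to bind the hindered ring diene, hydrogen may add 1,2, or the dienyl carbinol may ionise on prolonged heating. Fallback setting out from 16 and coming back at 20: Li in NH3/THF with t-BuOH (1 equiv) at −78 °C, quenched with solid NH4Cl, effects 1,6-reduction of the linear dienone to the extended enolate, and kinetic protonation at C7 gives the β,γ-unsaturated ketone F6 with C8=C9 in place. HF·pyridine gives the diol F7, Ac2O/pyridine acetylates the C2–OH to F8, and Me4NBH(OAc)3 reduces the ketone under direction of the 4β-OH to 20.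

**Further compounds**
F1 | step 9 | α-(3-chlorobenzoyloxy) methyl ketone from 13 (C1 epimers) | CC(=O)C(C)(OC(=O)c1cccc(Cl)c1)[C@@H](O[Si](C)(C)C(C)(C)C)C[C@@](O[Si](CC)(CC)CC)(C(C)C)CC(=O)/C=C/C
F2 | step 9 | bis(TBS enol ether) of F1 (2-siloxyallyl ester and 2-siloxydiene) | C=C(O[Si](C)(C)C(C)(C)C)C(C)(OC(=O)c1cccc(Cl)c1)[C@@H](O[Si](C)(C)C(C)(C)C)C[C@@](O[Si](CC)(CC)CC)(C(C)C)/C=C(O[Si](C)(C)C(C)(C)C)/C=C/C
F3 | step 9 | bicyclic C10 ketone with C6=C7 TBS enol ether | CC(C)(C)[Si](C)(C)OC2=C[C@H](C)CC(=O)[C@@]3(C)[C@@H](O[Si](C)(C)C(C)(C)C)C[C@@](O[Si](CC)(CC)CC)(C(C)C)[C@H]23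
F4 | step 9 | C9=C10 enol triflate of F3 | CC(C)(C)[Si](C)(C)OC2=C[C@H](C)C=C(OS(=O)(=O)C(F)(F)F)[C@@]3(C)[C@@H](O[Si](C)(C)C(C)(C)C)C[C@@](O[Si](CC)(CC)CC)(C(C)C)[C@H]23
F5 | step 7 | β-hydroxy Weinreb amide from 9 | C=C=C(C)[C@@H](O[Si](C)(C)C(C)(C)C)C[C@@](O)(C(C)C)CC(=O)N(C)OC
F6 | step 14 | 2α-OTBS-4β-OTES-6-oxo-8-ene (β,γ-unsaturated ketone) | O=C2CC(C)=CC[C@@]3(C)[C@@H](O[Si](C)(C)C(C)(C)C)C[C@@](O[Si](CC)(CC)CC)(C(C)C)[C@H]23
F7 | step 14 | 2α,4β-dihydroxy-6-oxo-8-ene | O=C2CC(C)=CC[C@@]3(C)[C@@H](O)C[C@@](O)(C(C)C)[C@H]23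
F8 | step 14 | 2α-acetoxy-4β-hydroxy-6-oxo-8-ene | O=C2CC(C)=CC[C@@]3(C)[C@@H](OC(C)=O)C[C@@](O)(C(C)C)[C@H]23
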